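**Strategy.** Both terminal benzene rings (rings A and C) are disconnected to a four‑membered ring plus an alkyne, so the central ring B is the only arene that is bought. Rings A and C are phloroglucinol rings in which the oxygen‑bearing carbons C2, C4 and C6 alternate with the carbon‑substituted C1 (butanoyl), C3 (methyl) and C5 (CH2 bridge). A vinylketene released from a 3‑ethoxycyclobutenone and an ynol ether map exactly onto this pattern. One twofold Danheiser‑type benzannulation forms C3–C4, C1–C2 and C4–C5 in both rings and fixes where OH, methyl, H and the bridge sit. Its precursor is a butanoyl‑trimethoxybenzene (ring B) carrying two (2‑ethoxy‑4‑oxocyclobut‑2‑en‑1‑yl)methyl arms.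

Key step: step 7

Remark (numbering): ring B is the central ring, rings A and C the terminal rings, numbered C1 (butanoyl), C2 (O), C3 (methyl), C4 (O), C5 (CH2 bridge), C6 (O).
Remark (stereochemistry): the target is achiral; the alkene geometry of 6 and the two stereocentres of 15 are erased in steps 3 and 7.
Remark (order of events): the butanoyl group of ring B is introduced only after both formyl‑derived arms are in place, because an enolisable aryl ketone would compete with the ring for the formylating agent and would deactivate the ring towards a second formylation.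
Remark (supply): compounds 1, 2, 5, 8, 12 and 16 are taken to be purchasable.

**Step 1**
Reactants: 1 1,3,5‑trimethoxybenzene; 2 dichloromethyl methyl ether
Product: 4 2,4,6‑trimethoxybenzene‑1,3‑dicarbaldehyde, via bis(α‑chloro ether) 3 (not isolated)
Conditions: Cl2CHOMe (4 equiv), TiCl4 (4.4 equiv), CH2Cl2, 0 °C → rt; then ice‑water
Reagents that add atoms: dichloromethyl methyl ether (2), COC(Cl)Cl; water, O
Why: Twofold Rieche formylation, in which the ring is still activated by three methoxy groups after the first substitution, whereas the ring carrying two acceptors should not react a third time.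

**Step 2**
Reactants: 4 2,4,6‑trimethoxybenzene‑1,3‑dicarbaldehyde; 5 ethyl (triphenylphosphoranylidene)acetate
Product: 6 diethyl (2E,2′E)‑3,3′‑(2,4,6‑trimethoxy‑1,3‑phenylene)bis(prop‑2‑enoate)
Conditions: Ph3P=CHCO2Et (2.5 equiv), PhMe, 100 °C
Reagents that add atoms: ethyl (triphenylphosphoranylidene)acetate (5), CCOC(=O)C=P(c1ccccc1)(c1ccccc1)c1ccccc1
Why: Wittig olefination with a stabilised ylide, which should give the E enoates under thermodynamic control, although the geometry is irrelevant because the double bonds are saturated in step 3.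

**Step 3**
Reactants: 6 diethyl (2E,2′E)‑3,3′‑(2,4,6‑trimethoxy‑1,3‑phenylene)bis(prop‑2‑enoate)
Product: 7 diethyl 3,3′‑(2,4,6‑trimethoxy‑1,3‑phenylene)dipropanoate
Conditions: H2 (1 atm), Pd/C (10 wt%), EtOAc, rt
Reagents that add atoms: none
Why: Catalytic hydrogenation of the two conjugated C=C bonds, under which the arene, the aryl ethers and the esters are inert.

**Step 4**
Reactants: 7 diethyl 3,3′‑(2,4,6‑trimethoxy‑1,3‑phenylene)dipropanoate; 8 butanoyl chloride
Product: 9 diethyl 3,3′‑(5‑butanoyl‑2,4,6‑trimethoxy‑1,3‑phenylene)dipropanoate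
Conditions: PrCOCl (1.3 equiv), AlCl3 (3.5 equiv), CH2Cl2, −10 → 0 °C; ice/1 M HCl
Reagents that add atoms: butanoyl chloride (8), CCCC(Cl)=O
Why: Friedel–Crafts acylation at the only free position of ring B, which lies ortho to two methoxy groups and para to the third, with the low temperature chosen to prevent AlCl3‑mediated loss of the methoxy groups ortho to the new ketone.

**Step 5**
Reactants: 9 diethyl 3,3′‑(5‑butanoyl‑2,4,6‑trimethoxy‑1,3‑phenylene)dipropanoate
Product: 11 3,3′‑(5‑butanoyl‑2,4,6‑trimethoxy‑1,3‑phenylene)dipropanoic acid, via dilithium dicarboxylate 10 (not isolated)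
Conditions: LiOH·H2O (4 equiv), THF/MeOH/H2O, rt; then 1 M HCl to pH 2
Reagents that add atoms: lithium hydroxide, [Li+].[OH-]
Why: Ester saponification, which the hindered diortho‑substituted aryl ketone and the aryl methyl ethers should survive at room temperature.

**Step 6**
Reactants: 11 3,3′‑(5‑butanoyl‑2,4,6‑trimethoxy‑1,3‑phenylene)dipropanoic acid; 12 ethoxyethyne
Product: 15 1‑[3,5‑bis[(2‑ethoxy‑4‑oxocyclobut‑2‑en‑1‑yl)methyl]‑2,4,6‑trimethoxyphenyl]butan‑1‑one (mixture of diastereomers), via bis(acid chloride) 13 (not isolated), via bis(ketene) 14 (not isolated)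
Conditions: (COCl)2 (3 equiv), DMF (cat.), CH2Cl2, 0 °C → rt, evaporate; then ethoxyethyne (10 equiv), Et2O, 0 °C, Et3N (2.4 equiv, slow addition), → rt; neutral alumina
Reagents that add atoms: ethoxyethyne (12), C#COCC
Why: Et3N dehydrochlorinates the acid chlorides to monoalkylketenes, which the excess ynol ether should intercept in a ketene–alkyne [2+2] cycloaddition (ketene carbonyl carbon to the unsubstituted alkyne carbon) to give the 3‑ethoxycyclobutenones, whose new C4 stereocentres form without control and are destroyed in step 7.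

**Step 7**
Reactants: 15 1‑[3,5‑bis[(2‑ethoxy‑4‑oxocyclobut‑2‑en‑1‑yl)methyl]‑2,4,6‑trimethoxyphenyl]butan‑1‑one; 16 1‑ethoxyprop‑1‑yne
Product: 21 1‑[3,5‑bis[(4,6‑diethoxy‑2‑hydroxy‑3‑methylphenyl)methyl]‑2,4,6‑trimethoxyphenyl]butan‑1‑one, via bis(vinylketene) 17 (not isolated), via bis(alkenylcyclobutenone) 18 (not isolated), via bis(dienylketene) 19 (not isolated), via bis(cyclohexadienone) 20 (not isolated)
Conditions: 1‑ethoxyprop‑1‑yne (6 equiv), PhMe (0.05 M), 100 °C, sealed tube, argon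
Reagents that add atoms: 1‑ethoxyprop‑1‑yne (16), CC#COCC
Why: Proposed new method: each 3‑ethoxy‑4‑alkylcyclobutenone unit of 15 should open thermally (4π electrocyclic, the arylmethyl group turning outward) to the ethoxy‑vinylketene 17, whose ketene C=C adds ynol ether 16 in a [2+2] cycloaddition to give the 4‑alkenylcyclobutenone 18; a second 4π opening gives dienylketene 19, which closes by 6π electrocyclisation to cyclohexadienone 20 and tautomerises to the phenol. The closest known reaction is the Danheiser benzannulation of alkyl‑ and aryl‑substituted cyclobutenones with alkoxy‑ and siloxyalkynes, and the thermal opening of 3‑ethoxycyclobutenones to vinylketenes is known from their capture by amines and alcohols; new here are the 3‑alkoxy‑4‑alkyl four‑carbon partner and the twofold use in one molecule. Rings A and C are each closed in the same mode, a thermal disrotatory 6π electrocyclisation that forms C4–C5 after the cycloaddition has formed C3–C4 and C1–C2. No stereocentre is created, and the two stereocentres of 15 become sp2 carbons, so the diastereomer mixture converges on one product. The only selectivity needed is the head‑to‑tail sense of the [2+2] step, which the matched polarity secures: the alkyne carbon that carries methyl (β to oxygen, nucleophilic) attacks the ketene C=O carbon, and the O‑bearing alkyne carbon joins the ketene α‑carbon. The phenols that result are flanked by methyl and the CH2 bridge and should therefore resist acylation by ketene intermediates.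

**Step 8**
Reactants: 21 1‑[3,5‑bis[(4,6‑diethoxy‑2‑hydroxy‑3‑methylphenyl)methyl]‑2,4,6‑trimethoxyphenyl]butan‑1‑one; 8 butanoyl chloride
Product: 22 1‑[3,5‑bis[(3‑butanoyl‑2,4‑diethoxy‑6‑hydroxy‑5‑methylphenyl)methyl]‑2,4,6‑trimethoxyphenyl]butan‑1‑one
Conditions: PrCOCl (3 equiv), AlCl3 (8 equiv), CH2Cl2, −10 → 0 °C; ice/1 M HCl
Reagents that add atoms: butanoyl chloride (8), CCCC(Cl)=O
Why: Friedel–Crafts acylation at C1 of rings A and C, the only unsubstituted carbon of each, which is activated by two ortho ethoxy groups and the para aluminium phenoxide so that C‑acylation should outrun O‑acylation of the hindered phenols, while ring B is already fully substituted.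

**Step 9**
Reactants: 22 1‑[3,5‑bis[(3‑butanoyl‑2,4‑diethoxy‑6‑hydroxy‑5‑methylphenyl)methyl]‑2,4,6‑trimethoxyphenyl]butan‑1‑one
Product: 23 1‑[3,5‑bis[(3‑butanoyl‑2,4,6‑trihydroxy‑5‑methylphenyl)methyl]‑2,4,6‑trihydroxyphenyl]butan‑1‑one (target)
Conditions: BBr3 (12 equiv), CH2Cl2, −78 °C → rt; then H2O, 0 °C
Reagents that add atoms: none
Why: BBr3 ether cleavage (O‑complexation, then SN2 attack of bromide on methyl or ethyl), in which six of the seven ethers sit ortho to a ketone and are chelation‑assisted, the seventh (C4–OMe of ring B) is twisted out of plane and therefore basic, and the acyl group on every ring should protect the ArCH2–Ar bonds from acid‑induced cleavage.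

**Compound list**

1 | 1,3,5‑trimethoxybenzene | COc1cc(OC)cc(OC)c1 | starting material
2 | dichloromethyl methyl ether | COC(Cl)Cl | starting material
3 | 2,4‑bis[chloro(methoxy)methyl]‑1,3,5‑trimethoxybenzene (stereoisomer mixture) | COC(Cl)c1c(OC)cc(OC)c(C(Cl)OC)c1OC | intermediate (not isolated)
4 | 2,4,6‑trimethoxybenzene‑1,3‑dicarbaldehyde | COc1cc(OC)c(C=O)c(OC)c1C=O | intermediate
5 | ethyl (triphenylphosphoranylidene)acetate | CCOC(=O)C=P(c1ccccc1)(c1ccccc1)c1ccccc1 | starting material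
6 | diethyl (2E,2′E)‑3,3′‑(2,4,6‑trimethoxy‑1,3‑phenylene)bis(prop‑2‑enoate) | CCOC(=O)/C=C/c1c(OC)cc(OC)c(/C=C/C(=O)OCC)c1OC | intermediate
7 | diethyl 3,3′‑(2,4,6‑trimethoxy‑1,3‑phenylene)dipropanoate | CCOC(=O)CCc1c(OC)cc(OC)c(CCC(=O)OCC)c1OC | intermediate
8 | butanoyl chloride | CCCC(Cl)=O | starting material
9 | diethyl 3,3′‑(5‑butanoyl‑2,4,6‑trimethoxy‑1,3‑phenylene)dipropanoate | CCCC(=O)c1c(OC)c(CCC(=O)OCC)c(OC)c(CCC(=O)OCC)c1OC | intermediate
10 | dilithium 3,3′‑(5‑butanoyl‑2,4,6‑trimethoxy‑1,3‑phenylene)dipropanoate | CCCC(=O)c1c(OC)c(CCC(=O)[O-])c(OC)c(CCC(=O)[O-])c1OC.[Li+].[Li+] | intermediate (not isolated)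
11 | 3,3′‑(5‑butanoyl‑2,4,6‑trimethoxy‑1,3‑phenylene)dipropanoic acid | CCCC(=O)c1c(OC)c(CCC(=O)O)c(OC)c(CCC(=O)O)c1OC | intermediate
12 | ethoxyethyne (ethoxyacetylene) | C#COCC | starting material
13 | 3,3′‑(5‑butanoyl‑2,4,6‑trimethoxy‑1,3‑phenylene)dipropanoyl dichloride | CCCC(=O)c1c(OC)c(CCC(=O)Cl)c(OC)c(CCC(=O)Cl)c1OC | intermediate (not isolated)
14 | 1‑[2,4,6‑trimethoxy‑3,5‑bis(3‑oxoprop‑2‑en‑1‑yl)phenyl]butan‑1‑one (bis‑ketene) | CCCC(=O)c1c(OC)c(CC=C=O)c(OC)c(CC=C=O)c1OC | intermediate (not isolated)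
15 | 1‑[3,5‑bis[(2‑ethoxy‑4‑oxocyclobut‑2‑en‑1‑yl)methyl]‑2,4,6‑trimethoxyphenyl]butan‑1‑one (diastereomer mixture) | CCCC(=O)c1c(OC)c(CC2C(=O)C=C2OCC)c(OC)c(CC2C(=O)C=C2OCC)c1OC | intermediate
16 | 1‑ethoxyprop‑1‑yne | CC#COCC | starting material
17 | 1‑[3,5‑bis[(2Z)‑3‑ethoxy‑5‑oxopenta‑2,4‑dien‑1‑yl]‑2,4,6‑trimethoxyphenyl]butan‑1‑one (bis‑vinylketene; both arms drawn at the same stage) | CCCC(=O)c1c(OC)c(C/C=C(OCC)/C=C=O)c(OC)c(C/C=C(OCC)/C=C=O)c1OC | intermediate (not isolated)
18 | 1‑[3,5‑bis[(2Z)‑3‑ethoxy‑3‑(2‑ethoxy‑3‑methyl‑4‑oxocyclobut‑2‑en‑1‑yl)prop‑2‑en‑1‑yl]‑2,4,6‑trimethoxyphenyl]butan‑1‑one (ring stereocentres uncontrolled) | CCCC(=O)c1c(OC)c(C/C=C(OCC)/C2C(=O)C(C)=C2OCC)c(OC)c(C/C=C(OCC)/C2C(=O)C(C)=C2OCC)c1OC | intermediate (not isolated)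
19 | 1‑[3,5‑bis[(2Z,4E)‑3,5‑diethoxy‑6‑methyl‑7‑oxohepta‑2,4,6‑trien‑1‑yl]‑2,4,6‑trimethoxyphenyl]butan‑1‑one (bis‑dienylketene; the geometry that cyclises) | CCCC(=O)c1c(OC)c(C/C=C(OCC)/C=C(OCC)\C(C)=C=O)c(OC)c(C/C=C(OCC)/C=C(OCC)\C(C)=C=O)c1OC | intermediate (not isolated)
20 | 1‑[3,5‑bis[(2,4‑diethoxy‑5‑methyl‑6‑oxocyclohexa‑2,4‑dien‑1‑yl)methyl]‑2,4,6‑trimethoxyphenyl]butan‑1‑one (ring stereocentres uncontrolled) | CCCC(=O)c1c(OC)c(CC2C(=O)C(C)=C(OCC)C=C2OCC)c(OC)c(CC2C(=O)C(C)=C(OCC)C=C2OCC)c1OC | intermediate (not isolated)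
21 | 1‑[3,5‑bis[(4,6‑diethoxy‑2‑hydroxy‑3‑methylphenyl)methyl]‑2,4,6‑trimethoxyphenyl]butan‑1‑one | CCCC(=O)c1c(OC)c(Cc2c(O)c(C)c(OCC)cc2OCC)c(OC)c(Cc2c(O)c(C)c(OCC)cc2OCC)c1OC | intermediate
22 | 1‑[3,5‑bis[(3‑butanoyl‑2,4‑diethoxy‑6‑hydroxy‑5‑methylphenyl)methyl]‑2,4,6‑trimethoxyphenyl]butan‑1‑one | CCCC(=O)c1c(OC)c(Cc2c(O)c(C)c(OCC)c(C(=O)CCC)c2OCC)c(OC)c(Cc2c(O)c(C)c(OCC)c(C(=O)CCC)c2OCC)c1OC | intermediate
23 | 1‑[3,5‑bis[(3‑butanoyl‑2,4,6‑trihydroxy‑5‑methylphenyl)methyl]‑2,4,6‑trihydroxyphenyl]butan‑1‑one | CCCC(=O)c1c(O)c(C)c(O)c(Cc2c(O)c(Cc3c(O)c(C)c(O)c(C(=O)CCC)c3O)c(O)c(C(=O)CCC)c2O)c1O | target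

**Count.** Total: 9 steps. Longest linear sequence: 9 steps (1 → 23).

**Steps most likely to fail**

*Step 7.* The alkoxy‑vinylketene may reclose or oligomerise instead of adding the ynol ether. Ynol ether 16 may be depleted by retro‑ene loss of ethylene at the reaction temperature. The two arms may also stop at different stages, leaving half‑annulated material. Fallback, known chemistry only, setting out from 4 and coming back at 23: rings A and C are taken from a preformed arene instead of being built. Commercial 2,4,6‑trimethoxytoluene is lithiated between two methoxy groups (n‑BuLi, THF, 0 °C) to (2,4,6‑trimethoxy‑3‑methylphenyl)lithium F1, which adds twice to dialdehyde 4 to give (2,4,6‑trimethoxy‑1,3‑phenylene)bis[(2,4,6‑trimethoxy‑3‑methylphenyl)methanol] F2. Ionic hydrogenation (Et3SiH, TFA, CH2Cl2, 0 °C) gives 1,3,5‑trimethoxy‑2,4‑bis[(2,4,6‑trimethoxy‑3‑methylphenyl)methyl]benzene F3. Threefold Friedel–Crafts butanoylation with 8 (AlCl3, CH2Cl2, 0 °C) at the one free position of each ring gives 1‑[3,5‑bis[(3‑butanoyl‑2,4,6‑trimethoxy‑5‑methylphenyl)methyl]‑2,4,6‑trimethoxyphenyl]butan‑1‑one F4, and BBr3 then cleaves the nine methyl ethers to give 23.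

*Step 8.* The free phenols may be O‑acylated in competition with C‑acylation. The benzylic CH2–aryl bonds of the still unacylated, very electron‑rich terminal rings may also be cleaved or migrate in the AlCl3/HCl medium before the ketones are in place. Fallback, setting out from 21 and coming back at 22: a Houben–Hoesch acylation with a nitrilium electrophile, which does not acylate oxygen. Butanenitrile, ZnCl2 and HCl gas in Et2O at 0 °C should give the bis(ketiminium chloride) of 22, F5, which is hydrolysed in warm water to 22.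

*Step 9.* The C4 methoxy group of ring B, which has no carbonyl neighbour, may be cleaved incompletely. The HBr generated may also cause protodebenzylation or scrambling at the CH2 bridges. Fallback, setting out from 1 and 8 and coming back at 23: no late dealkylation at all, because the three rings are joined as free phloroglucinols. Compound 1 is acylated with 8 (AlCl3, CH2Cl2, 0 °C) to 1‑(2,4,6‑trimethoxyphenyl)butan‑1‑one F6, which BBr3 converts into 1‑(2,4,6‑trihydroxyphenyl)butan‑1‑one F7 at the monomer stage. Commercial 2‑methylbenzene‑1,3,5‑triol is acylated with 8 (AlCl3, PhNO2) to 1‑(2,4,6‑trihydroxy‑3‑methylphenyl)butan‑1‑one F8, whose single free ring position is aminomethylated with dimethyl(methylidene)ammonium iodide to 1‑[3‑[(dimethylamino)methyl]‑2,4,6‑trihydroxy‑5‑methylphenyl]butan‑1‑one F9. Heating F7 with two equivalents of F9 in dioxane expels dimethylamine, and the resulting ortho‑quinone methide is captured at both free positions of F7 to give 23.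

**Further compounds**

F1 | step 7 | (2,4,6‑trimethoxy‑3‑methylphenyl)lithium | [Li]c1c(OC)c(C)c(OC)cc1OC
F2 | step 7 | (2,4,6‑trimethoxy‑1,3‑phenylene)bis[(2,4,6‑trimethoxy‑3‑methylphenyl)methanol] (diastereomer mixture) | COc1cc(OC)c(C(O)c2c(OC)cc(OC)c(C)c2OC)c(OC)c1C(O)c1c(OC)cc(OC)c(C)c1OC
F3 | step 7 | 1,3,5‑trimethoxy‑2,4‑bis[(2,4,6‑trimethoxy‑3‑methylphenyl)methyl]benzene | COc1cc(OC)c(Cc2c(OC)cc(OC)c(C)c2OC)c(OC)c1Cc1c(OC)cc(OC)c(C)c1OC
F4 | step 7 | 1‑[3,5‑bis[(3‑butanoyl‑2,4,6‑trimethoxy‑5‑methylphenyl)methyl]‑2,4,6‑trimethoxyphenyl]butan‑1‑one | CCCC(=O)c1c(OC)c(Cc2c(OC)c(C)c(OC)c(C(=O)CCC)c2OC)c(OC)c(Cc2c(OC)c(C)c(OC)c(C(=O)CCC)c2OC)c1OC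
F5 | step 8 | bis(ketiminium chloride) of 22 | CCCC(=O)c1c(OC)c(Cc2c(O)c(C)c(OCC)c(C(=[NH2+])CCC)c2OCC)c(OC)c(Cc2c(O)c(C)c(OCC)c(C(=[NH2+])CCC)c2OCC)c1OC.[Cl-].[Cl-]
F6 | step 9 | 1‑(2,4,6‑trimethoxyphenyl)butan‑1‑one | CCCC(=O)c1c(OC)cc(OC)cc1OC
F7 | step 9 | 1‑(2,4,6‑trihydroxyphenyl)butan‑1‑one | CCCC(=O)c1c(O)cc(O)cc1O
F8 | step 9 | 1‑(2,4,6‑trihydroxy‑3‑methylphenyl)butan‑1‑one | CCCC(=O)c1c(O)cc(O)c(C)c1O
F9 | step 9 | 1‑[3‑[(dimethylamino)methyl]‑2,4,6‑trihydroxy‑5‑methylphenyl]butan‑1‑one | CCCC(=O)c1c(O)c(C)c(O)c(CN(C)C)c1O
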